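**Plan**
1. Labels: lactone C3 carries the ring A benzyl group and C4 the ring B benzyl group. C5 of ring B carries the chain Cb(H)(CcH2OH)–Ca(H)(OH)–ring C.
2. Enabling feature: the chain is a 1,3-diol (oxygens on Cc and Ca). Cc is a lone CH2OH on the ring B methine Cb, and Ca is a benzylic carbinol para to the ring C oxygen. This is the pattern left when CH2=O adds across a ring B–CH=CH–ring C stilbene.
3. Cuts, in retrosynthetic order: the benzyl-type groups and the O–CH2–O bridge; Cb–Cc and Ca–O of the 1,3-dioxane (Prins); ring B C5–vinyl (Heck); C3–CH2(ring A) (enolate alkylation); ring B–CH2 (aryl copper opening of a cyclopropane-fused lactone).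
4. Forward order: the cyclopropane and lactone rings form together, then ring B, ring A and ring C are attached in turn. The dioxane is the last ring closed and is opened again.
5. Stereochemistry: C4 comes from (R)-epichlorohydrin and C3 from alkylation anti to the C4 substituent. Cb comes from the alkene face chosen by the chiral acid, and Ca from suprafacial addition to the E-alkene (trans-dioxane).

Key step: step 13

Assumption: the sense of induction of the catalyst on a stilbene cannot be derived from the terminal styrene cases. Both antipodes are available from (R)- or (S)-BINOL, and the one that gives the (4R,5R)-dioxane is meant.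

**Step 1**
Reactants: 1 (R)-epichlorohydrin; 2 dimethyl malonate
Product: 5 methyl (1S,5R)-2-oxo-3-oxabicyclo[3.1.0]hexane-1-carboxylate, via oxiranylmethyl malonate 3 (not isolated), via cyclopropyl carbinol 4 (not isolated)
Conditions: NaOMe, MeOH, 0 °C → reflux
Reagents that add atoms: none
Why: In this tandem malonate alkylation–lactonisation the malonate anion opens the epoxide at its CH2, the alkoxide displaces chloride to give the transposed epoxide 3, the re-formed anion opens 3 in a 3-exo-tet closure with inversion to give 4, and the alkoxide lactonises onto the cis ester, so the one stereocentre of 1 fixes both ring-fusion centres of 5.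

**Step 2**
Reactants: 6 4-bromo-2-methoxyphenol
Product: 7 4-bromo-2-methoxy-1-(methoxymethoxy)benzene
Conditions: NaH, THF, 0 °C; MOMCl, 0 °C → rt
Reagents that add atoms: chloromethyl methyl ether, COCCl
Why: Williamson-type O-alkylation of the phenoxide gives an acetal ether that tolerates magnesium, hot wet DMSO and amide base and can later be removed beside a benzyl ether.

**Step 3**
Reactants: 7 4-bromo-2-methoxy-1-(methoxymethoxy)benzene; 5 methyl (1S,5R)-2-oxo-3-oxabicyclo[3.1.0]hexane-1-carboxylate
Product: 9 methyl (4R)-4-[3-methoxy-4-(methoxymethoxy)benzyl]-2-oxooxolane-3-carboxylate (C3 labile and left undefined), via aryl Grignard reagent 8 (not isolated)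
Conditions: Mg, THF, 45 °C; then CuBr·SMe2 (15 mol %), 5, THF, −30 → 0 °C; aq. NH4Cl
Reagents that add atoms: none
Why: In this copper-catalysed homoconjugate addition of a Grignard reagent to a doubly activated cyclopropane the aryl copper species attacks the unsubstituted cyclopropane CH2 in SN2 fashion and expels the malonate-type enolate, so the CH stereocentre of 5 is untouched and becomes C4 (R).

**Step 4**
Reactants: 9 methyl (4R)-4-[3-methoxy-4-(methoxymethoxy)benzyl]-2-oxooxolane-3-carboxylate
Product: 10 (4R)-4-[3-methoxy-4-(methoxymethoxy)benzyl]oxolan-2-one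
Conditions: LiCl, DMSO–H2O, 135 °C
Reagents that add atoms: none
Why: Krapcho demethoxycarbonylation removes the activating ester under neutral conditions (chloride dealkylates it and the carboxylate loses CO2), which leaves the lactone, the MOM ether and C4 unchanged.

**Step 5**
Reactants: 11 4-(benzyloxy)-3-methoxybenzaldehyde
Product: 12 [4-(benzyloxy)-3-methoxyphenyl]methanol
Conditions: NaBH4, MeOH, 0 °C
Reagents that add atoms: none
Why: Borohydride reduction of an aromatic aldehyde is clean and leaves the benzyl ether untouched.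

**Step 6**
Reactants: 12 [4-(benzyloxy)-3-methoxyphenyl]methanol
Product: 13 1-(benzyloxy)-4-(bromomethyl)-2-methoxybenzene
Conditions: PBr3, Et2O, 0 °C
Reagents that add atoms: phosphorus tribromide, BrP(Br)Br
Why: Bromodehydroxylation of a benzylic alcohol through its phosphite ester is fast at 0 °C, and the labile electron-rich bromide is used directly.

**Step 7**
Reactants: 10 (4R)-4-[3-methoxy-4-(methoxymethoxy)benzyl]oxolan-2-one; 13 1-(benzyloxy)-4-(bromomethyl)-2-methoxybenzene
Product: 15 (3R,4R)-3-[4-(benzyloxy)-3-methoxybenzyl]-4-[3-methoxy-4-(methoxymethoxy)benzyl]oxolan-2-one, via lithium enolate 14 (not isolated)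
Conditions: LiN(SiMe3)2, THF, −78 °C; 13, DMPU, −78 → −30 °C
Reagents that add atoms: none
Why: In this lactone enolate alkylation, the standard entry to dibenzylbutyrolactones, the bromide approaches the enolate face opposite the C4 benzyl group, which sets C3 as R (3,4-trans, also the thermodynamic isomer).

**Step 8**
Reactants: 15 (3R,4R)-3-[4-(benzyloxy)-3-methoxybenzyl]-4-[3-methoxy-4-(methoxymethoxy)benzyl]oxolan-2-one
Product: 16 (3R,4R)-3-[4-(benzyloxy)-3-methoxybenzyl]-4-(4-hydroxy-3-methoxybenzyl)oxolan-2-one
Conditions: HCl (cat.), MeOH–THF, 45 °C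
Reagents that add atoms: none
Why: Acid-catalysed transacetalisation passes the CH2 unit of the phenolic MOM ether to methanol, while the benzyl ether and the γ-lactone are stable to dilute acid.

**Step 9**
Reactants: 16 (3R,4R)-3-[4-(benzyloxy)-3-methoxybenzyl]-4-(4-hydroxy-3-methoxybenzyl)oxolan-2-one
Product: 17 (3R,4R)-3-[4-(benzyloxy)-3-methoxybenzyl]-4-(4-hydroxy-3-iodo-5-methoxybenzyl)oxolan-2-one
Conditions: BnNMe3 ICl2, NaHCO3, CH2Cl2–MeOH, rt, dark
Reagents that add atoms: benzyltrimethylammonium dichloroiodate, C[N+](C)(C)Cc1ccccc1.Cl[I-]Cl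
Why: In this electrophilic aromatic iodination the bicarbonate-buffered dichloroiodate attacks free phenols but not aryl ethers, so ring A is spared, and in ring B the para and one ortho position of the phenol are blocked, which leaves only C5.

**Step 10**
Reactants: 11 4-(benzyloxy)-3-methoxybenzaldehyde
Product: 18 1-(benzyloxy)-4-ethenyl-2-methoxybenzene
Conditions: MePPh3Br, KOtBu, THF, 0 °C → rt
Reagents that add atoms: methyltriphenylphosphonium bromide, C[P+](c1ccccc1)(c1ccccc1)c1ccccc1.[Br-]
Why: Wittig methylenation of a non-enolisable aromatic aldehyde gives the ring C styrene in one operation.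

**Step 11**
Reactants: 17 (3R,4R)-3-[4-(benzyloxy)-3-methoxybenzyl]-4-(4-hydroxy-3-iodo-5-methoxybenzyl)oxolan-2-one; 18 1-(benzyloxy)-4-ethenyl-2-methoxybenzene
Product: 19 (3R,4R)-3-[4-(benzyloxy)-3-methoxybenzyl]-4-{3-[(E)-2-(4-benzyloxy-3-methoxyphenyl)ethenyl]-4-hydroxy-5-methoxybenzyl}oxolan-2-one
Conditions: Pd(OAc)2 (5 mol %), Bu4NCl, NaHCO3, DMF, 70 °C, Ar
Reagents that add atoms: none
Why: In this Mizoroki–Heck reaction zerovalent palladium inserts into the C–I bond, the halide-bound (neutral) pathway directs syn carbopalladation to the terminal carbon of the styrene, and syn β-hydride elimination gives the E-stilbene, with free ortho-iodophenols being tolerated partners.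

**Step 12**
Reactants: 19 (3R,4R)-3-[4-(benzyloxy)-3-methoxybenzyl]-4-{3-[(E)-2-(4-benzyloxy-3-methoxyphenyl)ethenyl]-4-hydroxy-5-methoxybenzyl}oxolan-2-one
Product: 20 benzyl carbonate of 19 at the ring B phenol ((E)-stilbene on the lactone core)
Conditions: BnOCOCl, K2CO3, acetone, 0 °C → rt
Reagents that add atoms: benzyl chloroformate, O=C(Cl)OCc1ccccc1
Why: O-acylation of the phenoxide with a chloroformate turns the ring B oxygen into a poor donor, and the carbonate is chosen over a carboxylic ester because it leaves in the final hydrogenolysis even if it migrates to an aliphatic hydroxyl.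

**Step 13**
Reactants: 20 benzyl carbonate of 19 ((E)-stilbene on the lactone core); 21 formaldehyde (charged as paraformaldehyde, two units are built in)
Product: 22 (4R,5R)-trans-4-(4-benzyloxy-3-methoxyphenyl)-5-(ring B aryl)-1,3-dioxane on the lactone core
Conditions: (CH2O)n, HN[P(=NSO2CF3)(O2C20H10Ar2)]2 (Ar = 4-tBuC6H4, BINOL-derived N-triflyl imidodiphosphorimidate, 5 mol %, antipode giving 22), CHCl3, 0 °C
Reagents that add atoms: none
Why: Proposed new method: the strongly acidic, confined imidodiphosphorimidate protonates the end of a formaldehyde oligomer inside its chiral pocket, alkene carbon Cb next to ring B attacks the activated CH2=O+ carbon (Cb–Cc bond), and the charge growing at Ca is quenched by the oxygen of the adjoining O–CH2–O unit (Ca–O bond) in a concerted but very asynchronous event. The closest known reaction type is the imidodiphosphorimidate-catalysed asymmetric Prins reaction of terminal styrenes with paraformaldehyde to 4-aryl-1,3-dioxanes, which has not been shown for a 1,2-diaryl alkene. The single new ring, the 1,3-dioxane, closes through a six-membered chair in which the hemiacetal-type oxygen captures the quinone-methide-like benzylic cation (formally 6-exo-trig, the delocalised Ca–ring C bond lying outside the ring) with both aryl groups equatorial. Cb is fixed by the alkene face that the chiral counter-anion leaves open (catalyst control, since the lactone stereocentres are remote), and Ca follows from suprafacial addition of carbon and oxygen to the E-alkene, which together give the trans-(4R,5R) ring. The regiochemistry (carbon to Cb, oxygen to Ca) is secured by the para-benzyloxy group of ring C, which stabilises charge at Ca, whereas ring B has its only ortho or para oxygen switched off as a carbonate and its methoxy group meta to Cb. Chemoselectivity for the alkene over Friedel–Crafts hydroxymethylation of the alkoxyarenes rests on the higher π-nucleophilicity of the para-alkoxystilbene, the low temperature and the absence of free acid outside the pocket.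

**Step 14**
Reactants: 22 (4R,5R)-trans-4,5-diaryl-1,3-dioxane on the lactone core
Product: 24 (1R,2R)-1,3-diol with two benzyl ethers plus the ring B benzyl carbonate, via bipyridinium salt 23 (not isolated)
Conditions: Me3SiOTf, 2,2'-bipyridyl, CH2Cl2, 0 °C → rt; then H2O, rt
Reagents that add atoms: none
Why: In this known silyl triflate–bipyridyl cleavage of methylene acetals the less hindered primary oxygen is silylated, the oxocarbenium ion left on the Ca oxygen is trapped by bipyridyl as 23, and water hydrolyses the N,O-acetal and the silyl ether, so only O–CH2 bonds break under weakly basic conditions and the Ca–O bond keeps its configuration.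

**Step 15**
Reactants: 24 (1R,2R)-1,3-diol with two benzyl ethers plus the ring B benzyl carbonate
Product: 25 target, (3R,4R)-4-{3-[(1R,2R)-1,3-dihydroxy-1-(4-hydroxy-3-methoxyphenyl)propan-2-yl]-4-hydroxy-5-methoxybenzyl}-3-(4-hydroxy-3-methoxybenzyl)oxolan-2-one
Conditions: H2 (1 atm), Pd/C (10 wt % Pd), EtOAc–EtOH, rt
Reagents that add atoms: none
Why: Catalytic hydrogenolysis in a neutral solvent cleaves aryl benzyl ethers and the benzyl carbonate (which then loses CO2) faster than the secondary benzylic alcohol, as is usual for arylglycerol-type lignin models, and touches no stereocentre.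

**Compound list**
1 | (R)-epichlorohydrin | ClC[C@H]1CO1 | starting material
2 | dimethyl malonate | COC(=O)CC(=O)OC | starting material
3 | dimethyl 2-{[(2R)-oxiran-2-yl]methyl}propanedioate (present as its sodium enolate) | COC(=O)C(C[C@@H]1CO1)C(=O)OC | intermediate
4 | dimethyl (2R)-2-(hydroxymethyl)cyclopropane-1,1-dicarboxylate (present as its alkoxide) | COC(=O)C1(C(=O)OC)C[C@H]1CO | intermediate
5 | methyl (1S,5R)-2-oxo-3-oxabicyclo[3.1.0]hexane-1-carboxylate | O=C1OC[C@@H]2C[C@]12C(=O)OC | intermediate
6 | 4-bromo-2-methoxyphenol | COc1cc(Br)ccc1O | starting material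
7 | 4-bromo-2-methoxy-1-(methoxymethoxy)benzene | COCOc1ccc(Br)cc1OC | intermediate
8 | [3-methoxy-4-(methoxymethoxy)phenyl]magnesium bromide | COCOc1ccc([Mg]Br)cc1OC | intermediate
9 | methyl (4R)-4-[3-methoxy-4-(methoxymethoxy)benzyl]-2-oxooxolane-3-carboxylate (C3 epimers) | COCOc1ccc(C[C@H]2COC(=O)C2C(=O)OC)cc1OC | intermediate
10 | (4R)-4-[3-methoxy-4-(methoxymethoxy)benzyl]oxolan-2-one | COCOc1ccc(C[C@H]2COC(=O)C2)cc1OC | intermediate
11 | 4-(benzyloxy)-3-methoxybenzaldehyde | COc1cc(C=O)ccc1OCc1ccccc1 | starting material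
12 | [4-(benzyloxy)-3-methoxyphenyl]methanol | COc1cc(CO)ccc1OCc1ccccc1 | intermediate
13 | 1-(benzyloxy)-4-(bromomethyl)-2-methoxybenzene | COc1cc(CBr)ccc1OCc1ccccc1 | intermediate
14 | lithium enolate of 10 | [Li+].COCOc1ccc(C[C@H]2COC([O-])=C2)cc1OC | intermediate
15 | (3R,4R)-3-[4-(benzyloxy)-3-methoxybenzyl]-4-[3-methoxy-4-(methoxymethoxy)benzyl]oxolan-2-one | COc1cc(C[C@H]2C(=O)OC[C@@H]2Cc2cc(OC)c(OCOC)cc2)ccc1OCc1ccccc1 | intermediate
16 | (3R,4R)-3-[4-(benzyloxy)-3-methoxybenzyl]-4-(4-hydroxy-3-methoxybenzyl)oxolan-2-one | COc1cc(C[C@H]2C(=O)OC[C@@H]2Cc2cc(OC)c(O)cc2)ccc1OCc1ccccc1 | intermediate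
17 | (3R,4R)-3-[4-(benzyloxy)-3-methoxybenzyl]-4-(4-hydroxy-3-iodo-5-methoxybenzyl)oxolan-2-one | COc1cc(C[C@H]2C(=O)OC[C@@H]2Cc2cc(OC)c(O)c(I)c2)ccc1OCc1ccccc1 | intermediate
18 | 1-(benzyloxy)-4-ethenyl-2-methoxybenzene | COc1cc(C=C)ccc1OCc1ccccc1 | intermediate
19 | (E)-hydroxystilbene on the lactone core (ring B phenol free, rings A and C as benzyl ethers) | COc1cc(C[C@H]2C(=O)OC[C@@H]2Cc2cc(OC)c(O)c(/C=C/c3ccc(OCc4ccccc4)c(OC)c3)c2)ccc1OCc1ccccc1 | intermediate
20 | (E)-stilbene on the lactone core, ring B phenol as benzyl carbonate | COc1cc(C[C@H]2C(=O)OC[C@@H]2Cc2cc(OC)c(OC(=O)OCc5ccccc5)c(/C=C/c3ccc(OCc4ccccc4)c(OC)c3)c2)ccc1OCc1ccccc1 | intermediate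
21 | formaldehyde (as paraformaldehyde) | C=O | starting material
22 | (4R,5R)-trans-4,5-diaryl-1,3-dioxane on the lactone core | COc1cc(C[C@H]2C(=O)OC[C@@H]2Cc2cc(OC)c(OC(=O)OCc6ccccc6)c([C@@H]4COCO[C@H]4c3ccc(OCc5ccccc5)c(OC)c3)c2)ccc1OCc1ccccc1 | intermediate
23 | bipyridinium triflate: Ca–O–CH2–N+(2,2'-bipyridyl), Cc–O–SiMe3 | COc1cc(C[C@H]2C(=O)OC[C@@H]2Cc2cc(OC)c(OC(=O)OCc6ccccc6)c([C@H](CO[Si](C)(C)C)[C@@H](OC[n+]7ccccc7-c8ccccn8)c3ccc(OCc5ccccc5)c(OC)c3)c2)ccc1OCc1ccccc1.[O-]S(=O)(=O)C(F)(F)F | intermediate
24 | (1R,2R)-1,3-diol, rings A and C as benzyl ethers, ring B phenol as benzyl carbonate | COc1cc(C[C@H]2C(=O)OC[C@@H]2Cc2cc(OC)c(OC(=O)OCc6ccccc6)c([C@H](CO)[C@@H](O)c3ccc(OCc5ccccc5)c(OC)c3)c2)ccc1OCc1ccccc1 | intermediate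
25 | (3R,4R)-4-{3-[(1R,2R)-1,3-dihydroxy-1-(4-hydroxy-3-methoxyphenyl)propan-2-yl]-4-hydroxy-5-methoxybenzyl}-3-(4-hydroxy-3-methoxybenzyl)oxolan-2-one | COc1cc(C[C@H]2C(=O)OC[C@@H]2Cc2cc(OC)c(O)c([C@H](CO)[C@@H](O)c3ccc(O)c(OC)c3)c2)ccc1O | target

**Total step count:** 15
**Longest linear sequence:** 11 steps (2, 3, 4, 7, 8, 9, 11, 12, 13, 14, 15)

**Steps most likely to fail**

**Step 13 (asymmetric Prins reaction).**
- Risk: the large, Lewis-basic substrate may fail to enter the confined acid or may block it, so that there is no turnover. The two alkene faces may be poorly differentiated. The activated formaldehyde may be diverted into hydroxymethylation of the alkoxyarenes.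
- The fallback uses known chemistry. It makes the Cb–Ca bond by an auxiliary-controlled anti aldol addition instead of functionalising an alkene. It sets out from 17 and comes back at 25.
- Compound 17 is benzylated (BnBr, K2CO3, DMF) to the ring B benzyl ether iodide F1.
- F1 is coupled with commercial BrZnCH2CO2tBu (Pd(dba)2, P(tBu)3, THF, rt) to the tert-butyl arylacetate F2. This Negishi-type arylation of a Reformatsky reagent is neutral enough for the lactone.
- CF3CO2H in CH2Cl2 gives the arylacetic acid F3. DCC and DMAP with (R)-4-benzyloxazolidin-2-one then give the N-arylacetyl imide F4.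
- The MgCl2-catalysed direct anti aldol addition to aldehyde 11 (MgCl2 10 mol %, Et3N, Me3SiCl, EtOAc, rt) should give the silylated (2S,3R)-anti aldol adduct F5. Soft enolisation touches only the imide. The auxiliary antipode is assigned on the chelated magnesium enolate model.
- NaBH4 in THF–H2O at 0 °C, followed by citric acid in MeOH, removes the auxiliary and the silyl group to give the tri-O-benzyl diol F6.
- Hydrogenolysis under the conditions of step 15 leads to 25.

**Step 14 (methylene acetal cleavage).**
- Risk: the para-benzyloxybenzylic Ca–O bond may ionise in competition with O–CH2 cleavage, with loss of configuration at Ca. Hydrolysis of the N,O-acetal may also stall.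
- The fallback removes the donor from ring C before the acetal is opened. It sets out from 22 and comes back at 25.
- Compound 22 is hydrogenolysed first (H2, Pd/C, EtOAc) to the triphenol dioxane F7.
- All three phenols are acylated (benzyl chloroformate, K2CO3, acetone) to the tris(benzyl carbonate) dioxane F8. Its ring C para-acyloxy group no longer supports a cation at Ca.
- The acetal can then be opened with the stronger classical reagent Me2BBr (CH2Cl2, −78 °C; aq. NaHCO3) to the tris(benzyl carbonate) diol F9.
- Neutral hydrogenolysis as in step 15 gives 25.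

**Step 11 (Heck coupling).**
- Risk: oxidative addition and insertion may be slow at the hindered, electron-rich iodophenol, palladium may precipitate, and the electron-rich styrene may be arylated at its internal carbon.
- The fallback forms the C=C bond by metathesis. It sets out from 17 and comes back at 20.
- Suzuki–Miyaura vinylation of 17 (K[CH2=CHBF3], PdCl2(dppf), Cs2CO3, THF–H2O, 70 °C) gives the 5-vinylphenol F10.
- Benzyl chloroformate and K2CO3 give its benzyl carbonate F11.
- Cross-metathesis of this ortho-substituted styrene, which homodimerises slowly, with an excess of 18 should give the E-stilbene 20. The catalyst is the second-generation Grubbs catalyst, (H2IMes)(PCy3)Cl2Ru=CHPh, in CH2Cl2 at 40 °C.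

**Further compounds**
F1 | step 13 | ring B benzyl ether of iodide 17 | COc1cc(C[C@H]2C(=O)OC[C@@H]2Cc2cc(OC)c(OCc3ccccc3)c(I)c2)ccc1OCc1ccccc1
F2 | step 13 | tert-butyl arylacetate at ring B C5 | COc1cc(C[C@H]2C(=O)OC[C@@H]2Cc2cc(OC)c(OCc3ccccc3)c(CC(=O)OC(C)(C)C)c2)ccc1OCc1ccccc1
F3 | step 13 | arylacetic acid at ring B C5 | COc1cc(C[C@H]2C(=O)OC[C@@H]2Cc2cc(OC)c(OCc3ccccc3)c(CC(=O)O)c2)ccc1OCc1ccccc1
F4 | step 13 | N-arylacetyl-(R)-4-benzyloxazolidin-2-one | COc1cc(C[C@H]2C(=O)OC[C@@H]2Cc2cc(OC)c(OCc3ccccc3)c(CC(=O)N4[C@H](Cc5ccccc5)COC4=O)c2)ccc1OCc1ccccc1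
F5 | step 13 | O-trimethylsilyl (2S,3R)-anti aldol adduct | COc1cc(C[C@H]2C(=O)OC[C@@H]2Cc2cc(OC)c(OCc3ccccc3)c([C@H](C(=O)N4[C@H](Cc5ccccc5)COC4=O)[C@@H](O[Si](C)(C)C)c6ccc(OCc7ccccc7)c(OC)c6)c2)ccc1OCc1ccccc1
F6 | step 13 | tri-O-benzyl (1R,2R)-1,3-diol | COc1cc(C[C@H]2C(=O)OC[C@@H]2Cc2cc(OC)c(OCc3ccccc3)c([C@H](CO)[C@@H](O)c6ccc(OCc7ccccc7)c(OC)c6)c2)ccc1OCc1ccccc1
F7 | step 14 | triphenol (4R,5R)-dioxane | COc1cc(C[C@H]2C(=O)OC[C@@H]2Cc2cc(OC)c(O)c([C@@H]4COCO[C@H]4c3ccc(O)c(OC)c3)c2)ccc1O
F8 | step 14 | tris(benzyl carbonate) (4R,5R)-dioxane | COc1cc(C[C@H]2C(=O)OC[C@@H]2Cc2cc(OC)c(OC(=O)OCc6ccccc6)c([C@@H]4COCO[C@H]4c3ccc(OC(=O)OCc5ccccc5)c(OC)c3)c2)ccc1OC(=O)OCc1ccccc1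
F9 | step 14 | tris(benzyl carbonate) (1R,2R)-1,3-diol | COc1cc(C[C@H]2C(=O)OC[C@@H]2Cc2cc(OC)c(OC(=O)OCc6ccccc6)c([C@H](CO)[C@@H](O)c3ccc(OC(=O)OCc5ccccc5)c(OC)c3)c2)ccc1OC(=O)OCc1ccccc1
F10 | step 11 | 5-vinylphenol on the lactone core | COc1cc(C[C@H]2C(=O)OC[C@@H]2Cc2cc(OC)c(O)c(C=C)c2)ccc1OCc1ccccc1
F11 | step 11 | benzyl carbonate of the 5-vinylphenol | COc1cc(C[C@H]2C(=O)OC[C@@H]2Cc2cc(OC)c(OC(=O)OCc3ccccc3)c(C=C)c2)ccc1OCc1ccccc1
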